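## Analysis of the target

The target 21 is the methyl ester of gyrophoric acid, a linear tridepside: three 2,4-dihydroxy-6-methylbenzoyl units, ring A (bearing the methyl ester, unprimed locants), ring B (central, primed locants) and ring C (terminal, double-primed locants), joined by the aryl ester bonds C7'–O4 and C7''–O4', where C7' and C7'' are the two depside carbonyl carbons. It has no stereocenter, so the problem is one of connectivity and regiochemistry only. Every ester carbonyl sits between an ortho oxygen and an ortho methyl group, so acyl transfer from these benzoic acids is slow. The two aryl esters are active acyl donors that tolerate neither alkoxide nor strong base, and the methyl ester has to survive as well. Three of the four free phenols (O-2, O-2', O-2'') are hydrogen-bonded to their carbonyls, whereas O-4'' is not. The hard part is that rings A and B must each be acylated on the 4-oxygen while the 2-oxygen stays free, and that ring B must be acylated on O-4' while its own hindered carboxyl is already an ester of ring A. The strategy rests on the substitution pattern of ring B: C1' carries the carboxyl bound to O-4 of ring A, C6' the methyl group, C3' and C5' are CH, and C2' and C4' carry two oxygens that must end up different. This pattern maps onto a vinylketene carrying the ester (C4', C1', C6', C5') and an alkoxyalkyne (C3', C2'), with the ketene carbon becoming the free phenol carbon C4' and the alkyne oxygen arriving as an ether on C2'.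

## Retrosynthetic reasoning

**21 from 20.** The last operation cuts four O–alkyl bonds: three benzyl ethers and the ethyl ether on O-2'. The ethyl group is the residue of the alkyne used to build ring B. It sits ortho to the C7' carbonyl, where a chelating Lewis acid can remove it, and benzyl ethers fall to the same reagent, so one step frees all four phenols. The forward reaction must leave both aryl esters and the methyl ester intact.

**20 from 16 and 19.** The C7''–O4' ester bond is cut. In 16 the only free hydroxyl is O-4', so the acylation has no selectivity question. Ring C is the one ring for which a pre-formed, doubly protected acid is trivial, so it is brought in as acid chloride 19.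

**19 from 1.** Acid chloride 19 comes from acid 18, which comes from ester 17 by hydrolysis, and 17 from 1 by double O-benzylation. Only functional-group changes are involved.

**16 from 10 and 11.** This is the strategic disconnection. Ring B is taken apart at C1'–C2', C3'–C4', C4'–C5' and C1'–C6', leaving the C7'–O4 ester untouched. Cutting here and not at the ester means the hindered depside bond is never made by acyl transfer from a di-ortho-substituted benzoic acid; the ring is grown from a carbon that already carries the ester. In the forward direction 10 rearranges to ketene 12, which combines with 11 through cyclobutenone 13, dienylketene 14 and dienone 15 to give phenol 16. The two oxygens of ring B come from different reactants and are therefore differentiated without any protecting-group step.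

**10 from 9.** The C=N2 unit is removed. The forward reaction is a diazo transfer onto the doubly activated methylene of the beta-keto ester.

**9 from 4 and 7.** The C(=O)–O4 bond is cut. In the forward sense this is an unhindered acylation of phenol 4 by acylketene 8, released thermally from 7. Reagent 7 is the C-acylation product of 5 with 6. The acyl carbon involved becomes C7', so the hindered depside bond is formed before it becomes hindered.

**4 from 1.** Phenol 4 needs O-2 masked and O-4 free, the reverse of the innate reactivity of 1. O-4 is therefore blocked first as the allyl ether 2, O-2 is benzylated to 3, and the allyl group is removed under neutral palladium catalysis.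

## Alternatives that were turned down

Alternative 1: Ring A is disconnected at C1–C6 and C2–C3. The pyranone ester A1, a 4-aroyloxy-6-methyl-2-pyrone whose acyl group is the complete benzyl-protected B–C unit, would undergo cycloaddition with methyl 3-methoxyprop-2-ynoate A2. Decarboxylative aromatization of the bicyclic adduct would then give the 2-O-methyl tri-O-benzyl tridepside A3.

- For: polarity is matched. The nucleophilic C3 of the pyranone meets the methoxy-bearing alkyne carbon and the electrophilic C6 meets the ester-bearing carbon. Aromatization is irreversible, and neither a diazo compound nor light is needed. On these points it is at least as secure as the chosen route.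
- Against: pyranone–alkyne cycloadditions need high temperatures. A1 is an enol ester of a vinylogous acid and an active acyl donor, so acyl migration to C3 or cleavage is expected to compete. A2 is a push–pull alkyne and a weak dienophile toward a diene that is not electron-rich.
- Against: the acyl part of A1, rings B and C, must first be assembled by classical depside chemistry with full protecting-group differentiation of ring B. The route is therefore no shorter, and its uncertain step comes last, on the most valuable material.
- Comparison: A3 still needs a chelation-assisted dealkylation ortho to an ester, the same kind of end step as in the chosen route. The chosen route places its uncertain step in the middle, at room temperature, on a small substrate, and solves the ring B differentiation that this alternative leaves to classical means.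

Alternative 2: Ring C is disconnected at C1''–C2'' and C5''–C6''. 1-Methoxy-1,3-bis(trimethylsilyloxy)buta-1,3-diene A4 would add across the alkyne of the aryl but-2-ynoate A5, a protected A–B didepside acylated on O-4'. Elimination of the methoxy group and desilylation would aromatize ring C and give the 2,2'-di-O-benzyl tridepside A6.

- For: ring C appears with both hydroxyls free. The hindered acyl transfer to O-4' is replaced by acylation with an unhindered alkynoic acid. The end step is a neutral hydrogenolysis of two benzyl ethers, milder than the Lewis acid step of the chosen route.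
- Against: a beta-methyl alkynoate is a sluggish partner for this diene. A5 contains two aryl esters, one of them the alkynoate itself, and A4 is a dienolate equivalent that can attack these carbonyls and cleave the link it is supposed to build on.
- Against: the aromatization can lose either the methoxy or the silyloxy group at C2'', so an O-methyl ether can form.
- Comparison: ring C is the ring that classical chemistry supplies most easily, so building it de novo gains least. The A–B didepside core of A5, with the ring B oxygens differentiated, must still be made conventionally. The chosen strategy spends its new bond construction on ring B, where the difficulty lies.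

Alternative 3: The C1'–C7' and C7'–O4 bonds are cut together. The ring B aryl iodide A7, already acylated on O-4' with the acyl group of 18, would combine with carbon monoxide A8 and methyl orsellinate 1 under palladium catalysis to give the tri-O-benzyl tridepside A9.

- For: it is the most convergent and the shortest of the four. Compound 1 is used unprotected because its hydrogen-bonded O-2 hydroxyl does not compete. A7 is reachable from 3-(benzyloxy)-5-methylphenol A10 by iodination para to the free hydroxyl and acylation with 19. Only hydrogenolysis of A9 remains afterwards. On step count and on the end step it is stronger than the chosen route.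
- Against: the iodide of A7 is flanked by a benzyloxy and a methyl group and is electron-rich. The acylpalladium intermediate is hindered, and the nucleophile is a weakly nucleophilic, ester-deactivated phenol. The conditions needed (base, heat, phenoxide) are those under which the aryl ester already present in A7 transesterifies, scrambling the depside. Reduction of the iodide and direct C–O coupling are further competing paths.
- Comparison: the chosen strategy never forms the hindered C1'–C7' bond or the hindered ester by substitution at a congested centre. It differentiates the ring B oxygens by their origin and not by a statistical monoprotection such as the one that A10 requires, at the price of a longer sequence.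

Key step: step 7

## Route

Step 1
Reactants: 1 methyl orsellinate (methyl 2,4-dihydroxy-6-methylbenzoate)
Product: 2 methyl 2-hydroxy-6-methyl-4-(prop-2-en-1-yloxy)benzoate
Conditions: allyl bromide (1.1 equiv), K2CO3, acetone, reflux
Reagents that add atoms: allyl bromide, C=CCBr
Why: Williamson etherification; the O-2 hydroxyl is hydrogen-bonded to the ester carbonyl and is much less acidic and nucleophilic than the O-4 hydroxyl para to the ester, so monoalkylation should occur at O-4.

Step 2
Reactants: 2 methyl 2-hydroxy-6-methyl-4-(prop-2-en-1-yloxy)benzoate
Product: 3 methyl 2-(benzyloxy)-6-methyl-4-(prop-2-en-1-yloxy)benzoate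
Conditions: BnBr, K2CO3, DMF, 60 °C
Reagents that add atoms: benzyl bromide, BrCc1ccccc1
Why: Williamson etherification of the remaining chelated phenol under more forcing conditions; the temperature is far below that of an aryl allyl Claisen rearrangement.

Step 3
Reactants: 3 methyl 2-(benzyloxy)-6-methyl-4-(prop-2-en-1-yloxy)benzoate
Product: 4 methyl 2-(benzyloxy)-4-hydroxy-6-methylbenzoate
Conditions: Pd(PPh3)4 (cat.), morpholine, THF, rt
Reagents that add atoms: none
Why: Tsuji–Trost deallylation; zerovalent palladium ionizes the aryl allyl ether to an allylpalladium phenoxide and morpholine takes up the allyl group, leaving the benzyl ether and the methyl ester untouched.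

Step 4
Reactants: 5 Meldrum's acid (2,2-dimethyl-1,3-dioxane-4,6-dione); 6 methacryloyl chloride
Product: 7 5-(1-hydroxy-2-methylprop-2-en-1-ylidene)-2,2-dimethyl-1,3-dioxane-4,6-dione (methacryloyl Meldrum's acid, enol form)
Conditions: pyridine, CH2Cl2, −10 °C → rt
Reagents that add atoms: none
Why: C-acylation of Meldrum's acid by an acid chloride; 6 has no alpha hydrogen and cannot form a ketene, and its alpha methyl group slows conjugate addition, so attack at the acyl carbon should dominate.

Step 5
Reactants: 7 methacryloyl Meldrum's acid; 4 methyl 2-(benzyloxy)-4-hydroxy-6-methylbenzoate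
Product: 9 methyl 2-(benzyloxy)-6-methyl-4-[(4-methyl-3-oxopent-4-enoyl)oxy]benzoate, via methacryloylketene 8 (not isolated)
Conditions: toluene, BHT (cat.), 90 °C
Reagents that add atoms: none
Why: Thermal cycloreversion of the acyl Meldrum's acid releases acylketene 8, and the only free hydroxyl of 4 adds to it to give the aryl beta-keto ester; the radical inhibitor guards the isopropenyl ketone against polymerization.

Step 6
Reactants: 9 methyl 2-(benzyloxy)-6-methyl-4-[(4-methyl-3-oxopent-4-enoyl)oxy]benzoate
Product: 10 methyl 2-(benzyloxy)-4-[(2-diazo-4-methyl-3-oxopent-4-enoyl)oxy]-6-methylbenzoate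
Conditions: 4-AcNHC6H4SO2N3, Et3N, MeCN, 0 °C
Reagents that add atoms: 4-acetamidobenzenesulfonyl azide, CC(=O)Nc1ccc(cc1)S(=O)(=O)N=[N+]=[N-]
Why: Regitz diazo transfer to the doubly activated methylene of a beta-keto ester; low temperature and a full equivalent of the azide are meant to let diazo transfer outrun base-induced side reactions of the enolate.

Step 7
Reactants: 10 methyl 2-(benzyloxy)-4-[(2-diazo-4-methyl-3-oxopent-4-enoyl)oxy]-6-methylbenzoate; 11 ethoxyacetylene
Product: 16 methyl 2-(benzyloxy)-4-[(2-ethoxy-4-hydroxy-6-methylbenzoyl)oxy]-6-methylbenzoate, via vinylketene 12 (not isolated), via vinylcyclobutenone 13 (not isolated), via dienylketene 14 (not isolated), via cyclohexadienone 15 (not isolated)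
Conditions: 11 (5 equiv), hν (300 nm, Pyrex), ClCH2CH2Cl (dilute), rt; then 80 °C
Reagents that add atoms: none
Why: Proposed new method: the vinylketene–alkoxyalkyne benzannulation triggered by photochemical Wolff rearrangement (Danheiser benzannulation) is the closest known reaction type and is established for alpha-diazo enones, and the photochemical Wolff rearrangement of 2-diazo-3-oxo esters to alkoxycarbonylketenes is established separately, but the two have not been shown together on an aryl 2-diazo-3-oxoalk-4-enoate, whose ketene carries an ester on its alpha carbon. Excitation of 10 expels dinitrogen with 1,2-shift of the isopropenyl group from the ketone carbon to the diazo carbon (C1'–C6'), giving ketene 12. The nucleophilic CH terminus of 11 attacks the ketene carbonyl carbon and the oxygen-bearing alkyne carbon closes onto the ketene alpha carbon in a [2+2] cycloaddition (C3'–C4' and C1'–C2'), giving racemic 13. Conrotatory 4-pi opening of 13 gives 14; this opening is reversible, so the isomer with the isopropenyl group cis to the ketene is drained by disrotatory 6-pi electrocyclization (C4'–C5'), which is the closure of ring B, and enolization of 15 gives the phenol. Regiochemistry follows from the polarization of both partners: the ketene carbon becomes C4' with a free hydroxyl and the ether carbon becomes C2' next to the ester-bearing C1'. The selectivity the step needs is periselectivity, [2+2] at the ketene C=C against hetero-[4+2] or oxa-6-pi closure through the carbonyl of the aryl ester; an ester carbonyl is a far poorer heterodiene terminus than a ketone carbonyl, and aromatization is the irreversible sink. No stereocenter remains in the product. Long-wavelength irradiation, dilution and excess 11 are chosen to spare the aryl ester from photo-Fries cleavage and to keep phenol 16 from trapping 12.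

Step 8
Reactants: 1 methyl orsellinate
Product: 17 methyl 2,4-bis(benzyloxy)-6-methylbenzoate
Conditions: BnBr (2.5 equiv), K2CO3, DMF, 60 °C
Reagents that add atoms: benzyl bromide, BrCc1ccccc1
Why: Double Williamson etherification; with excess halide and warming, the chelated O-2 hydroxyl is alkylated as well.

Step 9
Reactants: 17 methyl 2,4-bis(benzyloxy)-6-methylbenzoate
Product: 18 2,4-bis(benzyloxy)-6-methylbenzoic acid
Conditions: KOH, DMSO/H2O, 90 °C; then aq. HCl
Reagents that add atoms: potassium hydroxide, [K+].[OH-]
Why: Saponification of a di-ortho-substituted benzoate needs poorly solvated hydroxide and heat; benzyl ethers are inert to these conditions.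

Step 10
Reactants: 18 2,4-bis(benzyloxy)-6-methylbenzoic acid
Product: 19 2,4-bis(benzyloxy)-6-methylbenzoyl chloride
Conditions: (COCl)2, DMF (cat.), CH2Cl2, 0 °C → rt; concentrated and used crude
Reagents that add atoms: oxalyl chloride, ClC(=O)C(Cl)=O
Why: Acid chloride formation through the chloroiminium species from DMF; it is mild enough to keep the ortho benzyl ether, and the crude chloride is used at once.

Step 11
Reactants: 16 methyl 2-(benzyloxy)-4-[(2-ethoxy-4-hydroxy-6-methylbenzoyl)oxy]-6-methylbenzoate; 19 2,4-bis(benzyloxy)-6-methylbenzoyl chloride
Product: 20 methyl 2-(benzyloxy)-4-({4-[(2,4-bis(benzyloxy)-6-methylbenzoyl)oxy]-2-ethoxy-6-methylbenzoyl}oxy)-6-methylbenzoate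
Conditions: Et3N, DMAP (cat.), CH2Cl2, 0 °C → rt
Reagents that add atoms: none
Why: Nucleophilic acyl substitution with DMAP catalysis; O-4' is the only free hydroxyl in 16, so the site is fixed by the way ring B was built, and the mild amine base should not disturb the existing depside link.

Step 12
Reactants: 20 methyl 2-(benzyloxy)-4-({4-[(2,4-bis(benzyloxy)-6-methylbenzoyl)oxy]-2-ethoxy-6-methylbenzoyl}oxy)-6-methylbenzoate
Product: 21 methyl 4-({4-[(2,4-dihydroxy-6-methylbenzoyl)oxy]-2-hydroxy-6-methylbenzoyl}oxy)-2-hydroxy-6-methylbenzoate (target)
Conditions: BCl3 (excess), C6HMe5, CH2Cl2, −78 °C → rt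
Reagents that add atoms: none
Why: Lewis acid ether cleavage; the benzyl ethers ionize at low temperature and pentamethylbenzene captures the benzyl cations, and on warming the ethyl ether on O-2' is cleaved with chelation assistance, boron bridging the ether oxygen and the C7' carbonyl while chloride attacks the ethyl carbon. The aryl esters and the methyl ester have no comparably activated O–alkyl bond and should survive.

## Compound list

1 | methyl orsellinate (methyl 2,4-dihydroxy-6-methylbenzoate) | COC(=O)c1c(C)cc(O)cc1O | starting material
2 | methyl 2-hydroxy-6-methyl-4-(prop-2-en-1-yloxy)benzoate | COC(=O)c1c(C)cc(OCC=C)cc1O | intermediate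
3 | methyl 2-(benzyloxy)-6-methyl-4-(prop-2-en-1-yloxy)benzoate | COC(=O)c1c(C)cc(OCC=C)cc1OCc1ccccc1 | intermediate
4 | methyl 2-(benzyloxy)-4-hydroxy-6-methylbenzoate | COC(=O)c1c(C)cc(O)cc1OCc1ccccc1 | intermediate
5 | Meldrum's acid (2,2-dimethyl-1,3-dioxane-4,6-dione) | CC1(C)OC(=O)CC(=O)O1 | starting material
6 | methacryloyl chloride | CC(=C)C(Cl)=O | starting material
7 | 5-(1-hydroxy-2-methylprop-2-en-1-ylidene)-2,2-dimethyl-1,3-dioxane-4,6-dione | CC(=C)C(O)=C1C(=O)OC(C)(C)OC1=O | intermediate
8 | methacryloylketene (4-methylpenta-1,4-diene-1,3-dione), not isolated | CC(=C)C(=O)C=C=O | intermediate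
9 | methyl 2-(benzyloxy)-6-methyl-4-[(4-methyl-3-oxopent-4-enoyl)oxy]benzoate | COC(=O)c1c(C)cc(OC(=O)CC(=O)C(C)=C)cc1OCc1ccccc1 | intermediate
10 | methyl 2-(benzyloxy)-4-[(2-diazo-4-methyl-3-oxopent-4-enoyl)oxy]-6-methylbenzoate | COC(=O)c1c(C)cc(OC(=O)C(=[N+]=[N-])C(=O)C(C)=C)cc1OCc1ccccc1 | intermediate
11 | ethoxyacetylene | CCOC#C | starting material
12 | vinylketene: 3-(benzyloxy)-4-(methoxycarbonyl)-5-methylphenyl 3-methyl-2-(oxomethylidene)but-3-enoate, not isolated | COC(=O)c1c(C)cc(OC(=O)C(=C=O)C(C)=C)cc1OCc1ccccc1 | intermediate
13 | vinylcyclobutenone: 3-(benzyloxy)-4-(methoxycarbonyl)-5-methylphenyl 2-ethoxy-4-oxo-1-(prop-1-en-2-yl)cyclobut-2-ene-1-carboxylate, racemic, not isolated | COC(=O)c1c(C)cc(OC(=O)C2(C(C)=C)C(=O)C=C2OCC)cc1OCc1ccccc1 | intermediate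
14 | dienylketene: 3-(benzyloxy)-4-(methoxycarbonyl)-5-methylphenyl (2Z)-3-ethoxy-5-oxo-2-(prop-1-en-2-yl)penta-2,4-dienoate, not isolated | COC(=O)c1c(C)cc(OC(=O)/C(C(C)=C)=C(OCC)/C=C=O)cc1OCc1ccccc1 | intermediate
15 | cyclohexadienone: 3-(benzyloxy)-4-(methoxycarbonyl)-5-methylphenyl 6-ethoxy-2-methyl-4-oxocyclohexa-1,5-diene-1-carboxylate, not isolated | COC(=O)c1c(C)cc(OC(=O)C2=C(C)CC(=O)C=C2OCC)cc1OCc1ccccc1 | intermediate
16 | methyl 2-(benzyloxy)-4-[(2-ethoxy-4-hydroxy-6-methylbenzoyl)oxy]-6-methylbenzoate | COC(=O)c1c(C)cc(OC(=O)c2c(C)cc(O)cc2OCC)cc1OCc1ccccc1 | intermediate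
17 | methyl 2,4-bis(benzyloxy)-6-methylbenzoate | COC(=O)c1c(C)cc(OCc2ccccc2)cc1OCc1ccccc1 | intermediate
18 | 2,4-bis(benzyloxy)-6-methylbenzoic acid | OC(=O)c1c(C)cc(OCc2ccccc2)cc1OCc1ccccc1 | intermediate
19 | 2,4-bis(benzyloxy)-6-methylbenzoyl chloride | ClC(=O)c1c(C)cc(OCc2ccccc2)cc1OCc1ccccc1 | intermediate
20 | methyl 2-(benzyloxy)-4-({4-[(2,4-bis(benzyloxy)-6-methylbenzoyl)oxy]-2-ethoxy-6-methylbenzoyl}oxy)-6-methylbenzoate | COC(=O)c1c(C)cc(OC(=O)c2c(C)cc(OC(=O)c3c(C)cc(OCc4ccccc4)cc3OCc3ccccc3)cc2OCC)cc1OCc1ccccc1 | intermediate
21 | methyl 4-({4-[(2,4-dihydroxy-6-methylbenzoyl)oxy]-2-hydroxy-6-methylbenzoyl}oxy)-2-hydroxy-6-methylbenzoate | COC(=O)c1c(C)cc(OC(=O)c2c(C)cc(OC(=O)c3c(C)cc(O)cc3O)cc2O)cc1O | target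

## Step count and least certain steps

Total: 12 steps. Longest linear sequence: 8 steps (steps 1, 2, 3, 5, 6, 7, 11, 12). Step 4 and steps 8–10 are side branches.

**Step 7 (key step, proposed new method).** Four processes could divert it: closure through the oxygen of the aryl ester carbonyl instead of through carbon, either at the stage of the ketene–alkyne union or at the dienylketene; reaction of the diazo compound or its carbene with the electron-rich alkyne before the Wolff shift; photo-Fries cleavage of the aryl ester in the substrate or the product; and capture of the ketene by the phenol that the reaction itself produces. The alpha-ester vinylketene has no direct precedent in this benzannulation, so any of these may dominate.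

The fallback uses known depside chemistry, sets out from 2 and 4 and returns at 16. Compound 2 is O-ethylated (ethyl iodide, K2CO3, DMF) to methyl 2-ethoxy-6-methyl-4-(prop-2-en-1-yloxy)benzoate F1, which is saponified (KOH, aqueous ethanol, reflux) to 2-ethoxy-6-methyl-4-(prop-2-en-1-yloxy)benzoic acid F2. Oxalyl chloride with catalytic DMF converts F2 into 2-ethoxy-6-methyl-4-(prop-2-en-1-yloxy)benzoyl chloride F3, which acylates 4 (Et3N, DMAP) to give methyl 2-(benzyloxy)-4-{[2-ethoxy-6-methyl-4-(prop-2-en-1-yloxy)benzoyl]oxy}-6-methylbenzoate F4. Deallylation of F4 with Pd(PPh3)4 and morpholine gives 16. This gives up the ring construction and accepts a hindered acylation, but every operation is standard.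

**Step 12.** The primary ethyl ether may cleave slowly. Prolonged exposure to the Lewis acid at room temperature could then lead to scission of a depside link, O-demethylation of the chelated methyl ester, or C-benzylation of the electron-rich rings.

The fallback sets out from 16 and returns at 21; it moves the dealkylation to the sturdier didepside and makes the last operation a neutral hydrogenolysis. Compound 16 is treated with BCl3 and pentamethylbenzene to give methyl 4-[(2,4-dihydroxy-6-methylbenzoyl)oxy]-2-hydroxy-6-methylbenzoate F5. F5 is acylated with 19 (pyridine, CH2Cl2, 0 °C) at its only non-hydrogen-bonded hydroxyl, O-4', to give methyl 4-({4-[(2,4-bis(benzyloxy)-6-methylbenzoyl)oxy]-2-hydroxy-6-methylbenzoyl}oxy)-2-hydroxy-6-methylbenzoate F6. Hydrogenolysis of F6 (H2, Pd/C, ethyl acetate) gives 21.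

**Step 6 (with steps 4 and 5 behind it).** Under triethylamine the enolate of 9 may expel the aryloxide (reversion to the acylketene) or add to the isopropenyl ketone of a second molecule, in competition with diazo transfer. The acylation in step 4 may also suffer conjugate addition.

The fallback sets out from 4 and returns at 10; it never generates the enolate of the enone beta-keto ester and makes steps 4 and 5 unnecessary. Compound 4 is acylated with bromoacetyl bromide (pyridine, CH2Cl2) to methyl 2-(benzyloxy)-4-[(bromoacetyl)oxy]-6-methylbenzoate F7. N,N'-Bis(p-toluenesulfonyl)hydrazine and DBU convert F7 into methyl 2-(benzyloxy)-4-[(diazoacetyl)oxy]-6-methylbenzoate F8. DBU-catalysed aldol addition of F8 to methacrolein gives racemic methyl 2-(benzyloxy)-4-[(2-diazo-3-hydroxy-4-methylpent-4-enoyl)oxy]-6-methylbenzoate F9. Oxidation of the allylic alcohol of F9 with 2-iodoxybenzoic acid in DMSO gives 10.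

## Further compounds

F1 | step 7 | methyl 2-ethoxy-6-methyl-4-(prop-2-en-1-yloxy)benzoate | COC(=O)c1c(C)cc(OCC=C)cc1OCC
F2 | step 7 | 2-ethoxy-6-methyl-4-(prop-2-en-1-yloxy)benzoic acid | OC(=O)c1c(C)cc(OCC=C)cc1OCC
F3 | step 7 | 2-ethoxy-6-methyl-4-(prop-2-en-1-yloxy)benzoyl chloride | ClC(=O)c1c(C)cc(OCC=C)cc1OCC
F4 | step 7 | methyl 2-(benzyloxy)-4-{[2-ethoxy-6-methyl-4-(prop-2-en-1-yloxy)benzoyl]oxy}-6-methylbenzoate | COC(=O)c1c(C)cc(OC(=O)c2c(C)cc(OCC=C)cc2OCC)cc1OCc1ccccc1
F5 | step 12 | methyl 4-[(2,4-dihydroxy-6-methylbenzoyl)oxy]-2-hydroxy-6-methylbenzoate | COC(=O)c1c(C)cc(OC(=O)c2c(C)cc(O)cc2O)cc1O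
F6 | step 12 | methyl 4-({4-[(2,4-bis(benzyloxy)-6-methylbenzoyl)oxy]-2-hydroxy-6-methylbenzoyl}oxy)-2-hydroxy-6-methylbenzoate | COC(=O)c1c(C)cc(OC(=O)c2c(C)cc(OC(=O)c3c(C)cc(OCc4ccccc4)cc3OCc3ccccc3)cc2O)cc1O
F7 | step 6 | methyl 2-(benzyloxy)-4-[(bromoacetyl)oxy]-6-methylbenzoate | COC(=O)c1c(C)cc(OC(=O)CBr)cc1OCc1ccccc1
F8 | step 6 | methyl 2-(benzyloxy)-4-[(diazoacetyl)oxy]-6-methylbenzoate | COC(=O)c1c(C)cc(OC(=O)C=[N+]=[N-])cc1OCc1ccccc1
F9 | step 6 | methyl 2-(benzyloxy)-4-[(2-diazo-3-hydroxy-4-methylpent-4-enoyl)oxy]-6-methylbenzoate (racemic) | COC(=O)c1c(C)cc(OC(=O)C(=[N+]=[N-])C(O)C(C)=C)cc1OCc1ccccc1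
A1 | alternative 1 | 6-methyl-2-oxo-2H-pyran-4-yl 2-(benzyloxy)-4-{[2,4-bis(benzyloxy)-6-methylbenzoyl]oxy}-6-methylbenzoate | Cc1cc(OC(=O)c2c(C)cc(OC(=O)c3c(C)cc(OCc4ccccc4)cc3OCc3ccccc3)cc2OCc2ccccc2)cc(=O)o1
A2 | alternative 1 | methyl 3-methoxyprop-2-ynoate | COC#CC(=O)OC
A3 | alternative 1 | methyl 4-({2-(benzyloxy)-4-[(2,4-bis(benzyloxy)-6-methylbenzoyl)oxy]-6-methylbenzoyl}oxy)-2-methoxy-6-methylbenzoate | COC(=O)c1c(C)cc(OC(=O)c2c(C)cc(OC(=O)c3c(C)cc(OCc4ccccc4)cc3OCc3ccccc3)cc2OCc2ccccc2)cc1OC
A4 | alternative 2 | 1-methoxy-1,3-bis(trimethylsilyloxy)buta-1,3-diene | COC(O[Si](C)(C)C)=CC(=C)O[Si](C)(C)C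
A5 | alternative 2 | methyl 2-(benzyloxy)-4-{[2-(benzyloxy)-4-(but-2-ynoyloxy)-6-methylbenzoyl]oxy}-6-methylbenzoate | COC(=O)c1c(C)cc(OC(=O)c2c(C)cc(OC(=O)C#CC)cc2OCc2ccccc2)cc1OCc1ccccc1
A6 | alternative 2 | methyl 2-(benzyloxy)-4-({2-(benzyloxy)-4-[(2,4-dihydroxy-6-methylbenzoyl)oxy]-6-methylbenzoyl}oxy)-6-methylbenzoate | COC(=O)c1c(C)cc(OC(=O)c2c(C)cc(OC(=O)c3c(C)cc(O)cc3O)cc2OCc2ccccc2)cc1OCc1ccccc1
A7 | alternative 3 | 3-(benzyloxy)-4-iodo-5-methylphenyl 2,4-bis(benzyloxy)-6-methylbenzoate | Cc1cc(OC(=O)c2c(C)cc(OCc3ccccc3)cc2OCc2ccccc2)cc(OCc2ccccc2)c1I
A8 | alternative 3 | carbon monoxide | [C-]#[O+]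
A9 | alternative 3 | methyl 4-({2-(benzyloxy)-4-[(2,4-bis(benzyloxy)-6-methylbenzoyl)oxy]-6-methylbenzoyl}oxy)-2-hydroxy-6-methylbenzoate | COC(=O)c1c(C)cc(OC(=O)c2c(C)cc(OC(=O)c3c(C)cc(OCc4ccccc4)cc3OCc3ccccc3)cc2OCc2ccccc2)cc1O
A10 | alternative 3 | 3-(benzyloxy)-5-methylphenol | Cc1cc(O)cc(OCc2ccccc2)c1
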